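**Plan**

- Retrosynthesis: ring C is cut at O1–C2 and C2–C3 (cyclodehydration, enolate benzoylation), then the C4–C4a acetyl bond (aryllithium acylation), then the piperidine at C3'–C4' (ring-closing metathesis), then N1'–C2' (allylic amination), and last the C8–C2' chain back to formylated 5-methoxyresorcinol.
- Forward: ring A is bought as 5-methoxyresorcinol, the piperidine ring closes in step 7, ring C closes last in step 11, and ring B arrives with benzoyl chloride.
- Stereochemistry: the only stereocentre, C2' (R), is set in step 6 by a chiral iridium phosphoramidite catalyst and is not touched afterwards.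
- Enabling feature: C2' carries C8 of ring A, N1' and C3', so it is the branched end of an aryl allyl unit; a but-3-enyl arm on N1' then places two terminal alkenes for closure of the six-membered ring at C3'=C4'.

Key step: step 7

Assumption: in step 6 the (Ra,Rc,Rc) ligand is taken to deliver the R amine, as it does with (E)-cinnamyl methyl carbonate and amines; if the sense is opposite for this arene, the mirror-image ligand is used.

**Route**

Step 1
Reactants: 1 5-methoxyresorcinol (5-methoxybenzene-1,3-diol); 2 chloromethyl methyl ether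
Product: 3 1-methoxy-3,5-bis(methoxymethoxy)benzene
Conditions: MOMCl (2.5 equiv), i-Pr2NEt (3 equiv), CH2Cl2, 0 °C to rt
Reagents that add atoms: chloromethyl methyl ether, COCCl
Why: O-alkylation of both phenols with an α-chloro ether (methoxymethyl ether formation) should be clean on this unhindered resorcinol and installs the acetal groups that later direct both lithiations.

Step 2
Reactants: 3 1-methoxy-3,5-bis(methoxymethoxy)benzene; 4 N,N-dimethylformamide
Product: 6 4-methoxy-2,6-bis(methoxymethoxy)benzaldehyde, via aryllithium 5 (not isolated)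
Conditions: n-BuLi (1.2 equiv), TMEDA, THF, 0 °C; DMF, 0 °C to rt; H2O
Reagents that add atoms: N,N-dimethylformamide, CN(C)C=O
Why: Directed ortho-metalation followed by formylation with DMF should occur at the carbon flanked by the two acetal ethers, because these coordinate lithium better than the methyl ether.

Step 3
Reactants: 6 4-methoxy-2,6-bis(methoxymethoxy)benzaldehyde; 7 ethyl (triphenylphosphoranylidene)acetate
Product: 8 ethyl (2E)-3-[4-methoxy-2,6-bis(methoxymethoxy)phenyl]prop-2-enoate
Conditions: Ph3P=CHCO2Et (1.3 equiv), toluene, 100 °C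
Reagents that add atoms: ethyl (triphenylphosphoranylidene)acetate, CCOC(=O)C=P(c1ccccc1)(c1ccccc1)c1ccccc1
Why: Wittig olefination with a stabilised ylide should give the E enoate selectively and tolerates the hindered, electron-rich aldehyde at elevated temperature.

Step 4
Reactants: 8 ethyl (2E)-3-[4-methoxy-2,6-bis(methoxymethoxy)phenyl]prop-2-enoate
Product: 9 (2E)-3-[4-methoxy-2,6-bis(methoxymethoxy)phenyl]prop-2-en-1-ol
Conditions: i-Bu2AlH (2.5 equiv), CH2Cl2, −78 °C; aq Rochelle salt
Reagents that add atoms: none
Why: 1,2-Reduction of the conjugated ester by an aluminium hydride at low temperature should give the E allylic alcohol without touching the alkene or the acetals.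

Step 5
Reactants: 9 (2E)-3-[4-methoxy-2,6-bis(methoxymethoxy)phenyl]prop-2-en-1-ol; 10 methyl chloroformate
Product: 11 (2E)-3-[4-methoxy-2,6-bis(methoxymethoxy)phenyl]prop-2-en-1-yl methyl carbonate
Conditions: ClCO2Me (1.5 equiv), pyridine, CH2Cl2, 0 °C
Reagents that add atoms: methyl chloroformate, COC(=O)Cl
Why: Acylation of the primary allylic alcohol with a chloroformate (carbonate formation) under basic conditions should avoid ionisation of the electron-rich cinnamyl system and gives the leaving group needed for iridium catalysis.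

Step 6
Reactants: 11 (2E)-3-[4-methoxy-2,6-bis(methoxymethoxy)phenyl]prop-2-en-1-yl methyl carbonate; 12 N-methylbut-3-en-1-amine
Product: 13 (1R)-N-(but-3-en-1-yl)-1-[4-methoxy-2,6-bis(methoxymethoxy)phenyl]-N-methylprop-2-en-1-amine
Conditions: [Ir(cod)Cl]2 (2 mol%), (Ra,Rc,Rc)-(1,1'-binaphthalene-2,2'-diyl) N,N-bis[1-(2-methoxyphenyl)ethyl]phosphoramidite (4 mol%), preactivated with n-PrNH2 (THF, 50 °C, then evaporation); 12 (1.3 equiv), THF, rt
Reagents that add atoms: N-methylbut-3-en-1-amine, CNCCC=C
Why: Iridium-catalysed asymmetric allylic amination, in which the cyclometalated iridium phosphoramidite ionises the carbonate to an (allyl)iridium species and the amine attacks the aryl-bearing terminus on the face left open by the ligand, should set C2' as R; the 2-methoxyphenyl ligand is chosen because it keeps selectivity with ortho-substituted cinnamyl carbonates.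

Step 7
Reactants: 13 (1R)-N-(but-3-en-1-yl)-1-[4-methoxy-2,6-bis(methoxymethoxy)phenyl]-N-methylprop-2-en-1-amine
Product: 16 (2R)-2-[4-methoxy-2,6-bis(methoxymethoxy)phenyl]-1-methyl-1,2,5,6-tetrahydropyridine, via diene ammonium tosylate 14 (not isolated), via tetrahydropyridinium tosylate 15 (not isolated)
Conditions: TsOH·H2O (1.0 equiv), CH2Cl2, rt; second-generation Grubbs catalyst RuCl2(=CHPh)(H2IMes)(PCy3) (5 mol%), 1,4-benzoquinone (10 mol%), CH2Cl2 (0.01 M), 40 °C; aq NaOH
Reagents that add atoms: none
Why: Ring-closing olefin metathesis by the metallacyclobutane mechanism: the ruthenium alkylidene first exchanges onto the unhindered butenyl terminus, then undergoes [2+2] cycloaddition with the vinyl group on C2' and retro-[2+2] to release the ring alkene, and ethene leaves the system. The closest known reaction type is the ring-closing metathesis of dienyl tertiary amines, as their ammonium sulfonates, to 1,2,5,6-tetrahydropyridines. The piperidine ring closes as a six-membered ring by forming C3'=C4' in a chain whose N1'–C2' bond is already in place, a closure that is entropically easy and is helped by the branched C2' substituent. No stereocentre is created, and C2' is a spectator that keeps its R configuration. The step needs cyclisation over oligomerisation, which high dilution secures, and it needs the new double bond to stay at C3'=C4', which protonation of N1', 1,4-benzoquinone as hydride scavenger and a short reaction time secure. Exactly one equivalent of sulfonic acid is used, so that only the weakly acidic ammonium ion is present and neither the acetal ethers nor the benzylic allylic C2'–N bond is ionised.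

Step 8
Reactants: 16 (2R)-2-[4-methoxy-2,6-bis(methoxymethoxy)phenyl]-1-methyl-1,2,5,6-tetrahydropyridine
Product: 17 (2R)-2-[4-methoxy-2,6-bis(methoxymethoxy)phenyl]-1-methylpiperidine
Conditions: H2 (1 atm), PtO2 (5 mol%), EtOAc, rt
Reagents that add atoms: none
Why: Heterogeneous catalytic hydrogenation of the cis-disubstituted ring alkene should be fast, and platinum is preferred to palladium so that the allylic benzylic C2'–N bond is not hydrogenolysed and the double bond does not migrate before reduction, which leaves C2' untouched.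

Step 9
Reactants: 17 (2R)-2-[4-methoxy-2,6-bis(methoxymethoxy)phenyl]-1-methylpiperidine; 18 N-methoxy-N-methylacetamide
Product: 20 1-[6-methoxy-2,4-bis(methoxymethoxy)-3-[(2R)-1-methylpiperidin-2-yl]phenyl]ethan-1-one, via aryllithium 19 (not isolated)
Conditions: n-BuLi (1.3 equiv), TMEDA, THF, −20 to 0 °C; MeC(O)N(OMe)Me (1.5 equiv), −78 °C to rt; H2O
Reagents that add atoms: N-methoxy-N-methylacetamide, CON(C)C(C)=O
Why: Directed ortho-metalation at one of the two equivalent ring positions between an acetal ether and the methyl ether, followed by Weinreb ketone synthesis, should give the methyl ketone without over-addition, while the non-acidic C2'–H is not removed and the stereocentre is kept.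

Step 10
Reactants: 20 1-[6-methoxy-2,4-bis(methoxymethoxy)-3-[(2R)-1-methylpiperidin-2-yl]phenyl]ethan-1-one; 21 benzoyl chloride
Product: 23 1-[6-methoxy-2,4-bis(methoxymethoxy)-3-[(2R)-1-methylpiperidin-2-yl]phenyl]-3-phenylpropane-1,3-dione, via lithium enolate 22 (not isolated)
Conditions: LiN(SiMe3)2 (3 equiv), THF, −78 °C; PhCOCl (1.1 equiv), −78 to 0 °C; aq NH4Cl
Reagents that add atoms: benzoyl chloride, O=C(Cl)c1ccccc1
Why: Crossed Claisen condensation, the C-acylation that a Baker–Venkataraman rearrangement delivers in the free-phenol series, should work because the kinetic lithium enolate of the methyl ketone is benzoylated and the excess base holds the 1,3-diketone as its enolate.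

Step 11
Reactants: 23 1-[6-methoxy-2,4-bis(methoxymethoxy)-3-[(2R)-1-methylpiperidin-2-yl]phenyl]-3-phenylpropane-1,3-dione
Product: 25 7-hydroxy-5-methoxy-8-[(2R)-1-methylpiperidin-2-yl]-2-phenyl-4H-chromen-4-one (CNP0152057.1), via dihydroxy diketone 24 (not isolated)
Conditions: 3 M HCl, MeOH, rt to 45 °C; aq NaHCO3
Reagents that add atoms: none
Why: Acid-catalysed acetal cleavage frees both phenols and the hydroxyl ortho to the diketone adds to the benzoyl carbonyl with loss of water (flavone cyclodehydration), which can close ring C only toward the 5-methoxy-7-hydroxy-8-piperidinyl pattern, and the moderate temperature is chosen to avoid retro-Mannich opening at C2'.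

**Compound list**

1 | 5-methoxyresorcinol (5-methoxybenzene-1,3-diol) | COc1cc(O)cc(O)c1 | starting material
2 | chloromethyl methyl ether | COCCl | starting material
3 | 1-methoxy-3,5-bis(methoxymethoxy)benzene | COCOc1cc(OC)cc(OCOC)c1 | intermediate
4 | N,N-dimethylformamide | CN(C)C=O | starting material
5 | [4-methoxy-2,6-bis(methoxymethoxy)phenyl]lithium | [Li]c1c(OCOC)cc(OC)cc1OCOC | intermediate
6 | 4-methoxy-2,6-bis(methoxymethoxy)benzaldehyde | COCOc1cc(OC)cc(OCOC)c1C=O | intermediate
7 | ethyl (triphenylphosphoranylidene)acetate | CCOC(=O)C=P(c1ccccc1)(c1ccccc1)c1ccccc1 | starting material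
8 | ethyl (2E)-3-[4-methoxy-2,6-bis(methoxymethoxy)phenyl]prop-2-enoate | CCOC(=O)/C=C/c1c(OCOC)cc(OC)cc1OCOC | intermediate
9 | (2E)-3-[4-methoxy-2,6-bis(methoxymethoxy)phenyl]prop-2-en-1-ol | OC/C=C/c1c(OCOC)cc(OC)cc1OCOC | intermediate
10 | methyl chloroformate | COC(=O)Cl | starting material
11 | (2E)-3-[4-methoxy-2,6-bis(methoxymethoxy)phenyl]prop-2-en-1-yl methyl carbonate | COC(=O)OC/C=C/c1c(OCOC)cc(OC)cc1OCOC | intermediate
12 | N-methylbut-3-en-1-amine | CNCCC=C | starting material
13 | (1R)-N-(but-3-en-1-yl)-1-[4-methoxy-2,6-bis(methoxymethoxy)phenyl]-N-methylprop-2-en-1-amine | COCOc1cc(OC)cc(OCOC)c1[C@@H](C=C)N(C)CCC=C | intermediate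
14 | (1R)-N-(but-3-en-1-yl)-1-[4-methoxy-2,6-bis(methoxymethoxy)phenyl]-N-methylprop-2-en-1-aminium 4-methylbenzenesulfonate | COCOc1cc(OC)cc(OCOC)c1[C@@H](C=C)[NH+](C)CCC=C.Cc1ccc(cc1)S(=O)(=O)[O-] | intermediate
15 | (2R)-2-[4-methoxy-2,6-bis(methoxymethoxy)phenyl]-1-methyl-1,2,5,6-tetrahydropyridin-1-ium 4-methylbenzenesulfonate | COCOc1cc(OC)cc(OCOC)c1[C@H]1C=CCC[NH+]1C.Cc1ccc(cc1)S(=O)(=O)[O-] | intermediate
16 | (2R)-2-[4-methoxy-2,6-bis(methoxymethoxy)phenyl]-1-methyl-1,2,5,6-tetrahydropyridine | COCOc1cc(OC)cc(OCOC)c1[C@H]1C=CCCN1C | intermediate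
17 | (2R)-2-[4-methoxy-2,6-bis(methoxymethoxy)phenyl]-1-methylpiperidine | COCOc1cc(OC)cc(OCOC)c1[C@H]1CCCCN1C | intermediate
18 | N-methoxy-N-methylacetamide | CON(C)C(C)=O | starting material
19 | [6-methoxy-2,4-bis(methoxymethoxy)-3-[(2R)-1-methylpiperidin-2-yl]phenyl]lithium | [Li]c1c(OC)cc(OCOC)c([C@H]2CCCCN2C)c1OCOC | intermediate
20 | 1-[6-methoxy-2,4-bis(methoxymethoxy)-3-[(2R)-1-methylpiperidin-2-yl]phenyl]ethan-1-one | CC(=O)c1c(OC)cc(OCOC)c([C@H]2CCCCN2C)c1OCOC | intermediate
21 | benzoyl chloride | O=C(Cl)c1ccccc1 | starting material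
22 | lithium 1-[6-methoxy-2,4-bis(methoxymethoxy)-3-[(2R)-1-methylpiperidin-2-yl]phenyl]ethen-1-olate | [Li]OC(=C)c1c(OC)cc(OCOC)c([C@H]2CCCCN2C)c1OCOC | intermediate
23 | 1-[6-methoxy-2,4-bis(methoxymethoxy)-3-[(2R)-1-methylpiperidin-2-yl]phenyl]-3-phenylpropane-1,3-dione | O=C(CC(=O)c1ccccc1)c1c(OC)cc(OCOC)c([C@H]2CCCCN2C)c1OCOC | intermediate
24 | 1-[2,4-dihydroxy-6-methoxy-3-[(2R)-1-methylpiperidin-2-yl]phenyl]-3-phenylpropane-1,3-dione | O=C(CC(=O)c1ccccc1)c1c(OC)cc(O)c([C@H]2CCCCN2C)c1O | intermediate
25 | 7-hydroxy-5-methoxy-8-[(2R)-1-methylpiperidin-2-yl]-2-phenyl-4H-chromen-4-one | COc1cc(O)c([C@H]2CCCCN2C)c2oc(-c3ccccc3)cc(=O)c12 | target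

**Count and risks**

Total step count: 11. Longest linear sequence: 11 steps, from compound 1 to compound 25.

Steps most likely to fail:

1. Step 6. The two ortho substituents crowd the branched allyl terminus, so the amine may attack the unsubstituted terminus or lose facial control, and the electron-rich product may re-ionise on the metal and erode in enantiomeric purity. The fallback replaces catalyst control by auxiliary control and runs from aldehyde 6 back to diene 13.
   - Condensation of 6 with (S)-2-methylpropane-2-sulfinamide and Ti(OEt)4 in THF at 60 °C should give (S)-N-[(E)-[4-methoxy-2,6-bis(methoxymethoxy)phenyl]methylidene]-2-methylpropane-2-sulfinamide F1.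
   - Addition of CH2=CHMgBr in CH2Cl2 at −78 °C through the magnesium-chelated chair should give (S)-N-[(1R)-1-[4-methoxy-2,6-bis(methoxymethoxy)phenyl]prop-2-en-1-yl]-2-methylpropane-2-sulfinamide F2, whose minor diastereomer can be removed by chromatography.
   - N-Methylation with LiN(SiMe3)2 and MeI in THF should give (S)-N-[(1R)-1-[4-methoxy-2,6-bis(methoxymethoxy)phenyl]prop-2-en-1-yl]-N,2-dimethylpropane-2-sulfinamide F3.
   - Brief treatment with HCl in MeOH at 0 °C should remove the sulfinyl group and give (1R)-1-[4-methoxy-2,6-bis(methoxymethoxy)phenyl]-N-methylprop-2-en-1-amine F4.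
   - Alkylation with 4-bromobut-1-ene, K2CO3 and NaI in MeCN at 60 °C returns to the route at compound 13.

2. Step 7. Incompletely protonated amine may deactivate the ruthenium carbene. Ruthenium hydrides may move the double bond toward C2', which would erase the stereocentre. The benzylic allylic C2'–N bond of the ammonium ion may also ionise slowly. The fallback makes nitrogen non-basic and runs from carbonate 11 back to tetrahydropyridine 16.
   - The iridium amination of 11 is run with but-3-en-1-amine, a less hindered primary nucleophile, to give (1R)-N-(but-3-en-1-yl)-1-[4-methoxy-2,6-bis(methoxymethoxy)phenyl]prop-2-en-1-amine F5.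
   - ClCO2Me and Et3N should convert it into methyl N-(but-3-en-1-yl)-N-[(1R)-1-[4-methoxy-2,6-bis(methoxymethoxy)phenyl]prop-2-en-1-yl]carbamate F6.
   - Ring-closing metathesis with the second-generation Grubbs catalyst RuCl2(=CHPh)(H2IMes)(PCy3) in CH2Cl2 at 40 °C, without acid, should give methyl (2R)-2-[4-methoxy-2,6-bis(methoxymethoxy)phenyl]-5,6-dihydropyridine-1(2H)-carboxylate F7.
   - Reduction of the carbamate to the N-methyl group with LiAlH4 in THF at reflux returns to the route at compound 16.

3. Step 9. Metalation may be slow or occur at another site, or the hindered aryllithium may take a proton from the acetamide and revert to 17. The fallback uses electrophilic acylation and runs from piperidine 17 back to diketone 24.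
   - HCl in MeOH at rt should remove both acetal ethers and give 5-methoxy-2-[(2R)-1-methylpiperidin-2-yl]benzene-1,3-diol F8, handled under argon.
   - Friedel–Crafts acetylation with BF3·OEt2 in AcOH at 70 °C should give 1-[2,4-dihydroxy-6-methoxy-3-[(2R)-1-methylpiperidin-2-yl]phenyl]ethan-1-one F9; the two free ring positions are equivalent.
   - The polyanion formed with LiN(SiMe3)2 (5 equiv) in THF at −78 °C is C-benzoylated with PhCOCl (1 equiv) and returns to the route at compound 24, which is cyclised under the acid conditions of step 11.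

Further compounds
F1 | step 6 | (S)-N-[(E)-[4-methoxy-2,6-bis(methoxymethoxy)phenyl]methylidene]-2-methylpropane-2-sulfinamide | CC(C)(C)[S@](=O)/N=C/c1c(OCOC)cc(OC)cc1OCOC
F2 | step 6 | (S)-N-[(1R)-1-[4-methoxy-2,6-bis(methoxymethoxy)phenyl]prop-2-en-1-yl]-2-methylpropane-2-sulfinamide | CC(C)(C)[S@](=O)N[C@H](C=C)c1c(OCOC)cc(OC)cc1OCOC
F3 | step 6 | (S)-N-[(1R)-1-[4-methoxy-2,6-bis(methoxymethoxy)phenyl]prop-2-en-1-yl]-N,2-dimethylpropane-2-sulfinamide | CC(C)(C)[S@](=O)N(C)[C@H](C=C)c1c(OCOC)cc(OC)cc1OCOC
F4 | step 6 | (1R)-1-[4-methoxy-2,6-bis(methoxymethoxy)phenyl]-N-methylprop-2-en-1-amine | CN[C@H](C=C)c1c(OCOC)cc(OC)cc1OCOC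
F5 | step 7 | (1R)-N-(but-3-en-1-yl)-1-[4-methoxy-2,6-bis(methoxymethoxy)phenyl]prop-2-en-1-amine | COCOc1cc(OC)cc(OCOC)c1[C@@H](C=C)NCCC=C
F6 | step 7 | methyl N-(but-3-en-1-yl)-N-[(1R)-1-[4-methoxy-2,6-bis(methoxymethoxy)phenyl]prop-2-en-1-yl]carbamate | COCOc1cc(OC)cc(OCOC)c1[C@@H](C=C)N(CCC=C)C(=O)OC
F7 | step 7 | methyl (2R)-2-[4-methoxy-2,6-bis(methoxymethoxy)phenyl]-5,6-dihydropyridine-1(2H)-carboxylate | COCOc1cc(OC)cc(OCOC)c1[C@H]1C=CCCN1C(=O)OC
F8 | step 9 | 5-methoxy-2-[(2R)-1-methylpiperidin-2-yl]benzene-1,3-diol | COc1cc(O)c([C@H]2CCCCN2C)c(O)c1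
F9 | step 9 | 1-[2,4-dihydroxy-6-methoxy-3-[(2R)-1-methylpiperidin-2-yl]phenyl]ethan-1-one | CC(=O)c1c(OC)cc(O)c([C@H]2CCCCN2C)c1O
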